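The route rests on cutting the C4–C4a bond of ring C. In ring A, the carbon bearing O1 (C8a) lies para to the pyrone-bearing C6. In the ring-opened aryl ether, the line O1–C8a···C6–C3'' is therefore a local symmetry element. The two carbons ortho to the ether oxygen (future C4a and C8) are constitutionally equivalent. Intramolecular Friedel–Crafts acylation of the (S)-3-aryloxy-3-phenylpropanoic acid closes ring C in one operation with no regiochemical choice, and it leaves the preset C2 stereocentre untouched. This acid carries benzyl ethers on both ring A oxygens and a hydrogenolysis-stable 2-(trimethylsilyl)ethyl group on the pyrone oxygen, so no reprotection is needed later.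

Key step: step 12

Remark (numbering): flavanone locants (O1, C2 to C8a) are used for the chromanone and doubly primed locants for the pyrone; C3'' is bonded to C6.
Remark (assumption): the (Sa,Sc,Sc) phosphoramidite is taken to deliver the (S) allylic ether. Both antipodes are commercial, so the mirror-image ligand is used if the sense of induction proves opposite.
Remark (axis): after ring closure ring A is unsymmetrical, so the hindered C6–C3'' bond may give two rotamers. The target defines no axial configuration, and such rotamers are carried on together.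
Remark (supply): 3,5-bis(benzyloxy)phenol is treated as a catalogue compound, which brings in the two-to-one differentiation of the phloroglucinol oxygens.

Step 1
Reactants: 1 pentan-3-one
Product: 2 trimethyl(pent-2-en-3-yloxy)silane (E/Z mixture)
Conditions: Me3SiOTf, Et3N, CH2Cl2, 0 °C
Reagents that add atoms: trimethylsilyl trifluoromethanesulfonate, C[Si](C)(C)OS(=O)(=O)C(F)(F)F
Why: Soft enolisation and O-silylation (silyl enol ether formation) of a symmetrical ketone can give only one regioisomer, and the alkene geometry is irrelevant because this double bond ends up in the pyrone ring.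

Step 2
Reactants: 2 trimethyl(pent-2-en-3-yloxy)silane; 3 malonyl dichloride
Product: 5 6-ethyl-4-hydroxy-5-methyl-2H-pyran-2-one, via diketo acid chloride 4 (not isolated)
Conditions: Et2O, −78 °C to rt
Reagents that add atoms: none
Why: In this silyl enol ether/malonyl dichloride pyrone annulation, C-acylation of the enol ether gives 4, whose ketone enol oxygen closes on the second acid chloride, and tautomerisation gives the 4-hydroxy-2-pyrone with ethyl at C6'' and methyl at C5''.

Step 3
Reactants: 5 6-ethyl-4-hydroxy-5-methyl-2H-pyran-2-one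
Product: 6 6-ethyl-4-hydroxy-3-iodo-5-methyl-2H-pyran-2-one
Conditions: NIS, MeCN, rt, dark
Reagents that add atoms: N-iodosuccinimide, O=C1CCC(=O)N1I
Why: Electrophilic iodination of an enolised β-keto lactone is used, and C3'' is the only unsubstituted ring carbon and the enolic, most nucleophilic one.

Step 4
Reactants: 6 6-ethyl-4-hydroxy-3-iodo-5-methyl-2H-pyran-2-one
Product: 7 6-ethyl-3-iodo-5-methyl-4-[2-(trimethylsilyl)ethoxy]-2H-pyran-2-one
Conditions: Me3SiCH2CH2OH, PPh3, DIAD, THF, 0 °C to rt
Reagents that add atoms: 2-(trimethylsilyl)ethanol, OCC[Si](C)(C)C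
Why: Mitsunobu etherification of acidic 4-hydroxy-2-pyrones with primary alcohols takes place on O4'' under neutral conditions, and it installs a group that tolerates hydrogenolysis and brief mild acid but falls to fluoride.

Step 5
Reactants: 8 3,5-bis(benzyloxy)phenol
Product: 9 [3,5-bis(benzyloxy)phenoxy]triisopropylsilane
Conditions: i-Pr3SiCl, imidazole, DMF, rt
Reagents that add atoms: chlorotriisopropylsilane, CC(C)[Si](Cl)(C(C)C)C(C)C
Why: Standard phenol silylation masks the future O1 with a bulky group that is a poor director of lithiation and shields its own ortho positions.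

Step 6
Reactants: 9 [3,5-bis(benzyloxy)phenoxy]triisopropylsilane; 7 6-ethyl-3-iodo-5-methyl-4-[2-(trimethylsilyl)ethoxy]-2H-pyran-2-one
Product: 12 3-{2,6-bis(benzyloxy)-4-[(triisopropylsilyl)oxy]phenyl}-6-ethyl-5-methyl-4-[2-(trimethylsilyl)ethoxy]-2H-pyran-2-one, via aryllithium 10 (not isolated), via arylzinc chloride 11 (not isolated)
Conditions: n-BuLi, THF, 0 °C; ZnCl2, THF, 0 °C to rt; 7, Pd2(dba)3 (2 mol %), RuPhos (8 mol %), THF, 60 °C
Reagents that add atoms: n-butyllithium, [Li]CCCC (lithium of 10 only); zinc chloride, Cl[Zn]Cl (zinc and chlorine of 11 only); no atom of either stays in 12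
Why: Directed ortho-metalation removes the C–H flanked by two coordinating benzyloxy groups (para to the silyl ether), and transmetalation to zinc tames the nucleophile so that the lactone survives a Negishi coupling run with a ligand made for di-ortho-substituted partners.

Step 7
Reactants: 12 3-{2,6-bis(benzyloxy)-4-[(triisopropylsilyl)oxy]phenyl}-6-ethyl-5-methyl-4-[2-(trimethylsilyl)ethoxy]-2H-pyran-2-one
Product: 13 3-[2,6-bis(benzyloxy)-4-hydroxyphenyl]-6-ethyl-5-methyl-4-[2-(trimethylsilyl)ethoxy]-2H-pyran-2-one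
Conditions: Bu4NF (1 equiv), AcOH (1 equiv), THF, 0 °C
Reagents that add atoms: none
Why: Fluoride desilylation of a phenolic silyl ether (good aryloxide leaving group on silicon) is far faster than attack on the C-bound trimethylsilyl group, so one buffered equivalent in the cold should free only the para phenol.

Step 8
Reactants: 14 (E)-cinnamyl alcohol
Product: 15 (E)-cinnamyl methyl carbonate
Conditions: ClCO2Me, pyridine, CH2Cl2, 0 °C
Reagents that add atoms: methyl chloroformate, COC(=O)Cl
Why: Simple O-acylation of a primary allylic alcohol gives the carbonate leaving group needed for the allylic substitution.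

Step 9
Reactants: 13 3-[2,6-bis(benzyloxy)-4-hydroxyphenyl]-6-ethyl-5-methyl-4-[2-(trimethylsilyl)ethoxy]-2H-pyran-2-one; 15 (E)-cinnamyl methyl carbonate
Product: 17 3-{2,6-bis(benzyloxy)-4-[(1S)-1-phenylprop-2-en-1-yloxy]phenyl}-6-ethyl-5-methyl-4-[2-(trimethylsilyl)ethoxy]-2H-pyran-2-one, via lithium aryloxide 16 (not isolated)
Conditions: LiOt-Bu (1 equiv), THF, rt; 15 (1.3 equiv), [Ir(cod)Cl]2 (2 mol %), (Sa,Sc,Sc)-1,1'-binaphthalene-2,2'-diyl N,N-bis(1-phenylethyl)phosphoramidite (4 mol %, pre-activated with n-PrNH2), THF, 50 °C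
Reagents that add atoms: lithium tert-butoxide, [Li+].[O-]C(C)(C)C (lithium of 16 only)
Why: In this iridium–phosphoramidite-catalysed asymmetric allylic etherification, the cyclometalated complex ionises the linear carbonate and the ortho-unsubstituted aryloxide attacks the benzylic terminus of the π-cinnamyl unit anti to the metal, so the branched ether forms and the ligand-controlled allyl face sets the future C2 as (S).

Step 10
Reactants: 17 3-{2,6-bis(benzyloxy)-4-[(1S)-1-phenylprop-2-en-1-yloxy]phenyl}-6-ethyl-5-methyl-4-[2-(trimethylsilyl)ethoxy]-2H-pyran-2-one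
Product: 19 3-{2,6-bis(benzyloxy)-4-[(1S)-3-hydroxy-1-phenylpropoxy]phenyl}-6-ethyl-5-methyl-4-[2-(trimethylsilyl)ethoxy]-2H-pyran-2-one, via B-alkyl-9-BBN adduct 18 (not isolated)
Conditions: 9-BBN, THF, 0 °C to rt; NaBO3·4H2O, THF–H2O, rt
Reagents that add atoms: 9-borabicyclo[3.3.1]nonane, B1C2CCCC1CCC2 (boron and its bicyclic frame, in 18 only); NaBO3·4H2O, [Na+].[Na+].O[B-]1(O)OO[B-](O)(O)OO1 (hydroxyl oxygen of 19)
Why: In this anti-Markovnikov hydroboration–oxidation, the bulky borane adds to the terminal carbon of the only unhindered alkene (the pyrone double bonds are tetrasubstituted and conjugated), the stereocentre is not involved, and perborate avoids strongly basic peroxide that could open the pyrone.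

Step 11
Reactants: 19 3-{2,6-bis(benzyloxy)-4-[(1S)-3-hydroxy-1-phenylpropoxy]phenyl}-6-ethyl-5-methyl-4-[2-(trimethylsilyl)ethoxy]-2H-pyran-2-one
Product: 21 (3S)-3-(3,5-bis(benzyloxy)-4-{6-ethyl-5-methyl-2-oxo-4-[2-(trimethylsilyl)ethoxy]-2H-pyran-3-yl}phenoxy)-3-phenylpropanoic acid, via aldehyde 20 (not isolated)
Conditions: TEMPO (20 mol %), PhI(OAc)2 (2.2 equiv), MeCN–H2O, rt
Reagents that add atoms: water, O
Why: Oxoammonium-catalysed (TEMPO) oxidation takes the primary alcohol through 20 and its hydrate to the acid in a chlorine-free, weakly acidic medium, which avoids ring chlorination of the electron-rich arene and base-induced β-elimination of the aryloxide.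

Step 12
Reactants: 21 (3S)-3-(3,5-bis(benzyloxy)-4-{6-ethyl-5-methyl-2-oxo-4-[2-(trimethylsilyl)ethoxy]-2H-pyran-3-yl}phenoxy)-3-phenylpropanoic acid
Product: 23 (2S)-5,7-bis(benzyloxy)-6-{6-ethyl-5-methyl-2-oxo-4-[2-(trimethylsilyl)ethoxy]-2H-pyran-3-yl}-2-phenylchroman-4-one, via mixed trifluoroacetic anhydride 22 (not isolated)
Conditions: (CF3CO)2O (2 equiv), CH2Cl2 (0.02 M), 0 °C; aq. NaHCO3
Reagents that add atoms: trifluoroacetic anhydride, O=C(OC(=O)C(F)(F)F)C(F)(F)F (trifluoroacetyl group of 22 only)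
Why: The anhydride turns the acid into 22, whose acyl carbon (or the acylium ion derived from it) is attacked by the ring A carbon ortho to the ether oxygen, and proton loss from the σ-complex gives the aryl ketone; this is an intramolecular Friedel–Crafts acylation, the established way from 3-aryloxy-3-arylpropanoic acids to chroman-4-ones. Ring C closes in a 6-exo-trig mode at the acyl carbon (its C=O stays outside the new ring), with the nucleophilic C4a=C8a bond of the arene inside the ring. The attacked carbon is ortho to O1, ortho to one benzyloxy group and para to the other, so the arene should react at 0 °C without Lewis or mineral acid. Regioselectivity is secured by the substrate, because C8a is para to C6 and the two benzyl ethers are alike, so both ortho carbons lead to the same constitution, and the new ketone deactivates ring A against a second acylation or trifluoroacetylation at C8. No stereocentre is formed, and C2 should keep its configuration because none of its bonds takes part and the cold, dilute, weakly acidic medium should not ionise the benzylic C2–O1 bond. The closure does break the symmetry of ring A, so two rotamers about C6–C3'' may appear, which is harmless for a target without defined axial configuration.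

Step 13
Reactants: 23 (2S)-5,7-bis(benzyloxy)-6-{6-ethyl-5-methyl-2-oxo-4-[2-(trimethylsilyl)ethoxy]-2H-pyran-3-yl}-2-phenylchroman-4-one
Product: 24 (2S)-6-{6-ethyl-5-methyl-2-oxo-4-[2-(trimethylsilyl)ethoxy]-2H-pyran-3-yl}-5,7-dihydroxy-2-phenylchroman-4-one
Conditions: H2 (1 atm), Pd/C, EtOAc–MeOH, rt
Reagents that add atoms: none
Why: Catalytic hydrogenolysis cleaves the two aryl benzyl ethers, while the silylethyl group, the fully substituted pyrone, the ketone and the cyclic C2–O1 ether are expected to persist at atmospheric pressure, so only the pyrone oxygen stays masked.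

Step 14
Reactants: 25 2-methylbut-3-en-2-ol
Product: 27 tert-butyl 2-methylbut-3-en-2-yl carbonate, via lithium alkoxide 26 (not isolated)
Conditions: n-BuLi, THF, −78 °C; Boc2O, −78 °C to rt
Reagents that add atoms: n-butyllithium, [Li]CCCC (lithium of 26 only); di-tert-butyl dicarbonate, CC(C)(C)OC(=O)OC(=O)OC(C)(C)C
Why: Alkoxycarbonylation of the preformed tertiary alkoxide is the usual way to acylate a hindered tertiary allylic alcohol.

Step 15
Reactants: 24 (2S)-6-{6-ethyl-5-methyl-2-oxo-4-[2-(trimethylsilyl)ethoxy]-2H-pyran-3-yl}-5,7-dihydroxy-2-phenylchroman-4-one; 27 tert-butyl 2-methylbut-3-en-2-yl carbonate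
Product: 28 (2S)-6-{6-ethyl-5-methyl-2-oxo-4-[2-(trimethylsilyl)ethoxy]-2H-pyran-3-yl}-5-hydroxy-7-[(2-methylbut-3-en-2-yl)oxy]-2-phenylchroman-4-one
Conditions: Pd(PPh3)4 (10 mol %), THF, 0 °C
Reagents that add atoms: none
Why: In this Tsuji–Trost O-allylation without added base, zerovalent palladium ionises 27 with loss of CO2, the released tert-butoxide deprotonates the acidic 7-OH (5-OH is held in the hydrogen bond to C4=O), and in the cold the phenoxide attacks the more substituted allyl terminus to give the tertiary ether without exposing C2 to base.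

Step 16
Reactants: 28 (2S)-6-{6-ethyl-5-methyl-2-oxo-4-[2-(trimethylsilyl)ethoxy]-2H-pyran-3-yl}-5-hydroxy-7-[(2-methylbut-3-en-2-yl)oxy]-2-phenylchroman-4-one
Product: 30 (2S)-6-{6-ethyl-5-methyl-2-oxo-4-[2-(trimethylsilyl)ethoxy]-2H-pyran-3-yl}-5,7-dihydroxy-8-(3-methylbut-2-en-1-yl)-2-phenylchroman-4-one, via cyclohexadienone 29 (not isolated)
Conditions: PhMe, 110 °C
Reagents that add atoms: none
Why: The [3,3] shift of this aromatic Claisen rearrangement can end productively only at C8 because the other ortho carbon C6 bears the pyrone, it inverts the allyl unit so that the 1,1-dimethylallyl ether becomes the prenyl group, 29 tautomerises to the phenol, and the geminal methyl groups allow a moderate temperature in a neutral solvent.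

Step 17
Reactants: 30 (2S)-6-{6-ethyl-5-methyl-2-oxo-4-[2-(trimethylsilyl)ethoxy]-2H-pyran-3-yl}-5,7-dihydroxy-8-(3-methylbut-2-en-1-yl)-2-phenylchroman-4-one
Product: 31 (2S)-6-(6-ethyl-4-hydroxy-5-methyl-2-oxo-2H-pyran-3-yl)-5,7-dihydroxy-8-(3-methylbut-2-en-1-yl)-2-phenylchroman-4-one (CNP0482269.1)
Conditions: Bu4NF, THF, 0 °C to rt; AcOH
Reagents that add atoms: none
Why: Fluoride-induced β-elimination (attack at silicon, loss of ethene), known for 2-(trimethylsilyl)ethyl esters and tetronates, frees the vinylogous acid without touching the prenyl group, and the flavanone is then present as its 7-phenoxide, a vinylogous carboxylate that resists the enolisation and ring opening that would racemise C2.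

Compound list
1 | pentan-3-one | CCC(=O)CC | starting material
2 | trimethyl(pent-2-en-3-yloxy)silane (E/Z mixture) | CC=C(CC)O[Si](C)(C)C | intermediate
3 | malonyl dichloride | O=C(Cl)CC(=O)Cl | starting material
4 | 4-methyl-3,5-dioxoheptanoyl chloride | CCC(=O)C(C)C(=O)CC(=O)Cl | intermediate (not isolated)
5 | 6-ethyl-4-hydroxy-5-methyl-2H-pyran-2-one | CCc1oc(=O)cc(O)c1C | intermediate
6 | 6-ethyl-4-hydroxy-3-iodo-5-methyl-2H-pyran-2-one | CCc1oc(=O)c(I)c(O)c1C | intermediate
7 | 6-ethyl-3-iodo-5-methyl-4-[2-(trimethylsilyl)ethoxy]-2H-pyran-2-one | CCc1oc(=O)c(I)c(OCC[Si](C)(C)C)c1C | intermediate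
8 | 3,5-bis(benzyloxy)phenol | Oc1cc(OCc2ccccc2)cc(OCc2ccccc2)c1 | starting material
9 | [3,5-bis(benzyloxy)phenoxy]triisopropylsilane | CC(C)[Si](Oc1cc(OCc2ccccc2)cc(OCc2ccccc2)c1)(C(C)C)C(C)C | intermediate
10 | {2,6-bis(benzyloxy)-4-[(triisopropylsilyl)oxy]phenyl}lithium | [Li]c1c(OCc2ccccc2)cc(O[Si](C(C)C)(C(C)C)C(C)C)cc1OCc1ccccc1 | intermediate (not isolated)
11 | {2,6-bis(benzyloxy)-4-[(triisopropylsilyl)oxy]phenyl}zinc chloride | Cl[Zn]c1c(OCc2ccccc2)cc(O[Si](C(C)C)(C(C)C)C(C)C)cc1OCc1ccccc1 | intermediate (not isolated)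
12 | 3-{2,6-bis(benzyloxy)-4-[(triisopropylsilyl)oxy]phenyl}-6-ethyl-5-methyl-4-[2-(trimethylsilyl)ethoxy]-2H-pyran-2-one | CCc1oc(=O)c(-c2c(OCc3ccccc3)cc(O[Si](C(C)C)(C(C)C)C(C)C)cc2OCc2ccccc2)c(OCC[Si](C)(C)C)c1C | intermediate
13 | 3-[2,6-bis(benzyloxy)-4-hydroxyphenyl]-6-ethyl-5-methyl-4-[2-(trimethylsilyl)ethoxy]-2H-pyran-2-one | CCc1oc(=O)c(-c2c(OCc3ccccc3)cc(O)cc2OCc2ccccc2)c(OCC[Si](C)(C)C)c1C | intermediate
14 | (E)-cinnamyl alcohol | OC/C=C/c1ccccc1 | starting material
15 | (E)-cinnamyl methyl carbonate | COC(=O)OC/C=C/c1ccccc1 | intermediate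
16 | lithium aryloxide of 13 | [Li+].CCc1oc(=O)c(-c2c(OCc3ccccc3)cc([O-])cc2OCc2ccccc2)c(OCC[Si](C)(C)C)c1C | intermediate (not isolated)
17 | 3-{2,6-bis(benzyloxy)-4-[(1S)-1-phenylprop-2-en-1-yloxy]phenyl}-6-ethyl-5-methyl-4-[2-(trimethylsilyl)ethoxy]-2H-pyran-2-one | CCc1oc(=O)c(-c2c(OCc3ccccc3)cc(O[C@@H](C=C)c3ccccc3)cc2OCc2ccccc2)c(OCC[Si](C)(C)C)c1C | intermediate
18 | B-alkyl-9-borabicyclo[3.3.1]nonane adduct of 17 (boron on the terminal carbon, S) | CCc1oc(=O)c(-c2c(OCc3ccccc3)cc(O[C@@H](CCB3C4CCCC3CCC4)c3ccccc3)cc2OCc2ccccc2)c(OCC[Si](C)(C)C)c1C | intermediate (not isolated)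
19 | 3-{2,6-bis(benzyloxy)-4-[(1S)-3-hydroxy-1-phenylpropoxy]phenyl}-6-ethyl-5-methyl-4-[2-(trimethylsilyl)ethoxy]-2H-pyran-2-one | CCc1oc(=O)c(-c2c(OCc3ccccc3)cc(O[C@@H](CCO)c3ccccc3)cc2OCc2ccccc2)c(OCC[Si](C)(C)C)c1C | intermediate
20 | (3S)-3-aryloxy-3-phenylpropanal corresponding to 19 | CCc1oc(=O)c(-c2c(OCc3ccccc3)cc(O[C@@H](CC=O)c3ccccc3)cc2OCc2ccccc2)c(OCC[Si](C)(C)C)c1C | intermediate (not isolated)
21 | (3S)-3-(3,5-bis(benzyloxy)-4-{6-ethyl-5-methyl-2-oxo-4-[2-(trimethylsilyl)ethoxy]-2H-pyran-3-yl}phenoxy)-3-phenylpropanoic acid | CCc1oc(=O)c(-c2c(OCc3ccccc3)cc(O[C@@H](CC(=O)O)c3ccccc3)cc2OCc2ccccc2)c(OCC[Si](C)(C)C)c1C | intermediate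
22 | mixed anhydride of 21 with trifluoroacetic acid (S) | CCc1oc(=O)c(-c2c(OCc3ccccc3)cc(O[C@@H](CC(=O)OC(=O)C(F)(F)F)c3ccccc3)cc2OCc2ccccc2)c(OCC[Si](C)(C)C)c1C | intermediate (not isolated)
23 | (2S)-5,7-bis(benzyloxy)-6-{6-ethyl-5-methyl-2-oxo-4-[2-(trimethylsilyl)ethoxy]-2H-pyran-3-yl}-2-phenylchroman-4-one | CCc1oc(=O)c(-c2c(OCc3ccccc3)cc3c(c2OCc2ccccc2)C(=O)C[C@@H](c2ccccc2)O3)c(OCC[Si](C)(C)C)c1C | intermediate
24 | (2S)-6-{6-ethyl-5-methyl-2-oxo-4-[2-(trimethylsilyl)ethoxy]-2H-pyran-3-yl}-5,7-dihydroxy-2-phenylchroman-4-one | CCc1oc(=O)c(-c2c(O)cc3c(c2O)C(=O)C[C@@H](c2ccccc2)O3)c(OCC[Si](C)(C)C)c1C | intermediate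
25 | 2-methylbut-3-en-2-ol | C=CC(C)(C)O | starting material
26 | lithium 2-methylbut-3-en-2-olate | [Li+].[O-]C(C)(C)C=C | intermediate (not isolated)
27 | tert-butyl 2-methylbut-3-en-2-yl carbonate | C=CC(C)(C)OC(=O)OC(C)(C)C | intermediate
28 | (2S)-6-{6-ethyl-5-methyl-2-oxo-4-[2-(trimethylsilyl)ethoxy]-2H-pyran-3-yl}-5-hydroxy-7-[(2-methylbut-3-en-2-yl)oxy]-2-phenylchroman-4-one | CCc1oc(=O)c(-c2c(OC(C)(C)C=C)cc3c(c2O)C(=O)C[C@@H](c2ccccc2)O3)c(OCC[Si](C)(C)C)c1C | intermediate
29 | (2S)-8-prenyl-8H-chromene-4,7-dione tautomer of 30 (C7=O, C8 sp3 and unassigned, C5=C6 and C4a=C8a double bonds) | CCc1oc(=O)c(C2=C(O)C3=C(O[C@H](c4ccccc4)CC3=O)C(CC=C(C)C)C2=O)c(OCC[Si](C)(C)C)c1C | intermediate (not isolated)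
30 | (2S)-6-{6-ethyl-5-methyl-2-oxo-4-[2-(trimethylsilyl)ethoxy]-2H-pyran-3-yl}-5,7-dihydroxy-8-(3-methylbut-2-en-1-yl)-2-phenylchroman-4-one | CCc1oc(=O)c(-c2c(O)c(CC=C(C)C)c3c(c2O)C(=O)C[C@@H](c2ccccc2)O3)c(OCC[Si](C)(C)C)c1C | intermediate
31 | (2S)-6-(6-ethyl-4-hydroxy-5-methyl-2-oxo-2H-pyran-3-yl)-5,7-dihydroxy-8-(3-methylbut-2-en-1-yl)-2-phenylchroman-4-one | CCc1oc(=O)c(-c2c(O)c(CC=C(C)C)c3c(c2O)C(=O)C[C@@H](c2ccccc2)O3)c(O)c1C | target

Total step count: 17.
Longest linear sequence: 14 steps (1–4, 6, 7, 9–13, 15–17).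

Steps most likely to fail

Step 12. Three processes could interfere:
- acid-induced ionisation of the benzylic C2–O1 bond, with loss of enantiopurity or β-elimination;
- intermolecular trifluoroacetylation of ring A outrunning the ring closure;
- acidolysis of the silylethyl group.

The fallback sets out from 21 and returns at 23. It forms the same C4–C4a bond with inverted polarity and without acid. Acid 21 is coupled with MeNHOMe·HCl (EDC·HCl, i-Pr2NEt, CH2Cl2) to the N-methoxy-N-methylamide F3. NBS (1 equiv, MeCN, −20 °C) brominates one of the two equivalent carbons ortho to the ether oxygen to give the aryl bromide F4. n-BuLi (THF, −90 °C) effects bromine–lithium exchange to the aryllithium F5. This closes at once on the amide carbonyl (Parham cyclisation) to the chelated tetrahedral adduct F6, and a mildly acidic work-up releases 23.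

Step 6. Deprotonation at a benzylic methylene followed by Wittig rearrangement could take the place of ring lithiation. The coupling could also be sluggish at two doubly flanked centres, with protodemetalation. The fallback sets out from 5 and 9 and returns at 12, using no strong base. Regitz diazo transfer (4-acetamidobenzenesulfonyl azide, Et3N, MeCN) converts 5 into 3-diazo-6-ethyl-5-methyl-2H-pyran-2,4(3H)-dione F1. Rh2(OAc)4 (PhCF3, 80 °C) then generates the electrophilic rhodium carbenoid. It substitutes the electron-rich arene 9 at the position between the two benzyloxy groups, since the silyl ether screens the other two. This gives the 3-aryl-4-hydroxypyrone F2. A Mitsunobu reaction with 2-(trimethylsilyl)ethanol, as in step 4, leads to 12.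

Step 15. Capture of the allyl palladium cation by the hindered 7-phenoxide could be slow. The tertiary ether could also re-ionise and drift to the linear ether, or the allyl unit could be lost by elimination. The fallback sets out from 24 and returns at 28. Copper-catalysed propargylic etherification (3-chloro-3-methylbut-1-yne, CuCl2·2H2O cat., DBU, MeCN, 0 °C) gives the 7-O-(1,1-dimethylpropargyl) ether F7. Semi-hydrogenation (H2, Pd/CaCO3–Pb(OAc)2, quinoline, EtOAc) turns it into 28.

Further compounds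
F1 | step 6 | 3-diazo-6-ethyl-5-methyl-2H-pyran-2,4(3H)-dione | CCC1=C(C)C(=O)C(=[N+]=[N-])C(=O)O1
F2 | step 6 | 3-{2,6-bis(benzyloxy)-4-[(triisopropylsilyl)oxy]phenyl}-6-ethyl-4-hydroxy-5-methyl-2H-pyran-2-one | CCc1oc(=O)c(-c2c(OCc3ccccc3)cc(O[Si](C(C)C)(C(C)C)C(C)C)cc2OCc2ccccc2)c(O)c1C
F3 | step 12 | (3S)-N-methoxy-N-methylamide of 21 | CCc1oc(=O)c(-c2c(OCc3ccccc3)cc(O[C@@H](CC(=O)N(C)OC)c3ccccc3)cc2OCc2ccccc2)c(OCC[Si](C)(C)C)c1C
F4 | step 12 | (3S)-amide F3 brominated ortho to the ether oxygen | CCc1oc(=O)c(-c2c(OCc3ccccc3)c(Br)c(O[C@@H](CC(=O)N(C)OC)c3ccccc3)cc2OCc2ccccc2)c(OCC[Si](C)(C)C)c1C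
F5 | step 12 | aryllithium from F4 (S) | CCc1oc(=O)c(-c2c(OCc3ccccc3)c([Li])c(O[C@@H](CC(=O)N(C)OC)c3ccccc3)cc2OCc2ccccc2)c(OCC[Si](C)(C)C)c1C
F6 | step 12 | lithium salt of the cyclic C4 hemiaminal (2S, C4 unassigned) | [Li+].CCc1oc(=O)c(-c2c(OCc3ccccc3)cc3c(c2OCc2ccccc2)C([O-])(N(C)OC)C[C@@H](c2ccccc2)O3)c(OCC[Si](C)(C)C)c1C
F7 | step 15 | (2S)-6-{6-ethyl-5-methyl-2-oxo-4-[2-(trimethylsilyl)ethoxy]-2H-pyran-3-yl}-5-hydroxy-7-[(2-methylbut-3-yn-2-yl)oxy]-2-phenylchroman-4-one | CCc1oc(=O)c(-c2c(OC(C)(C)C#C)cc3c(c2O)C(=O)C[C@@H](c2ccccc2)O3)c(OCC[Si](C)(C)C)c1C
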